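**Plan**

- Cuts: on ring A, the aryl–C(CH3)2CH=CH2 bond, back to an aryl prenyl ether (Claisen); the propane linker, back to a chalcone (aldol bond, ring A carbonyl later removed); C4–prenyl (Stille) and C5–CHO (from the aryl bromide); C2–C3 and O1–C2 of the dihydrofuran.
- Enabling feature: in ring B, C2 lies between O1 (on C7a) and C3H2 (on C3a). C7a=O together with C3a=CH2 is an ortho-quinone methide of ring B, so C2 can arrive as a one-carbon ammonium ylide whose ester later becomes C(CH3)2OH ([4+1] annulation).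
- Forward order: ring B arene → 2-(tosylmethyl)phenol → dihydrofuran ring (the only ring closed) → carbinol → CHO at C5, Br then prenyl at C4 → aldol with the ring A ketone → linker reduced to (CH2)3 → Claisen shift on ring A → MOM removal.
- Stereochemistry: C2 (R), the only stereocentre, is set in the annulation by the cinchona-derived quinuclidinium group that leaves in the ring closure; no later step acts at C2.

Key step: step 6

Assumption: of the pseudoenantiomeric O-methylquinine and O-methylquinidine, the one whose ylide gives the (2R)-ester is chosen by trial; nothing else changes with the choice.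

**Route**

Step 1
Reactants: 1 2,3-dihydroxybenzaldehyde
Product: 2 2-hydroxy-3-(methoxymethoxy)benzaldehyde
Conditions: NaH (2.2 equiv), DMF, 0 °C; MOMCl (1.05 equiv), 0 °C to rt
Reagents that add atoms: chloromethyl methyl ether (MOMCl), COCCl
Why: The dianion is alkylated at the 3-oxide, the more nucleophilic oxygen because the 2-oxide is delocalised into and chelated by the formyl group (selective Williamson-type O-alkylation of a catechol dianion).

Step 2
Reactants: 2 2-hydroxy-3-(methoxymethoxy)benzaldehyde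
Product: 3 5-bromo-2-hydroxy-3-(methoxymethoxy)benzaldehyde
Conditions: NBS, MeCN, 0 °C to rt
Reagents that add atoms: N-bromosuccinimide, O=C1CCC(=O)N1Br
Why: Electrophilic aromatic bromination should go para to the free phenol, which is also meta to the formyl group, and the acid-free NBS conditions spare the MOM acetal.

Step 3
Reactants: 3 5-bromo-2-hydroxy-3-(methoxymethoxy)benzaldehyde
Product: 4 4-bromo-2-(hydroxymethyl)-6-(methoxymethoxy)phenol
Conditions: NaBH4, MeOH–THF, 0 °C
Reagents that add atoms: none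
Why: Borohydride reduction of the aldehyde to the salicyl alcohol leaves the aryl bromide and the acetal untouched.

Step 4
Reactants: 4 4-bromo-2-(hydroxymethyl)-6-(methoxymethoxy)phenol; 5 sodium 4-methylbenzenesulfinate
Product: 6 4-bromo-2-(methoxymethoxy)-6-[(4-methylbenzenesulfonyl)methyl]phenol
Conditions: 5 (2 equiv), AcOH–H2O (3:1), 50 °C
Reagents that add atoms: sodium 4-methylbenzenesulfinate (5), Cc1ccc(cc1)S(=O)[O-].[Na+]
Why: Acid-promoted ionisation of the ortho-hydroxybenzyl alcohol gives a quinone-methide-like cation that the sulfinate captures at sulfur (benzylic substitution by a sulfinate), and the aryl MOM ether should tolerate warm aqueous acetic acid.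

Step 5
Reactants: 7 quinine or quinidine
Product: 8 O-methylquinine or O-methylquinidine
Conditions: NaH, DMF, rt; MeI (1.05 equiv), 0 °C
Reagents that add atoms: iodomethane, CI
Why: Williamson etherification of the preformed C9 alkoxide, which is methylated faster than the quinuclidine nitrogen is quaternised when MeI is kept to one equivalent.

Step 6
Reactants: 6 4-bromo-2-(methoxymethoxy)-6-[(4-methylbenzenesulfonyl)methyl]phenol; 8 O-methylquinine or O-methylquinidine, using the pseudoenantiomer that gives the (2R)-ester; 9 tert-butyl bromoacetate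
Product: 14 tert-butyl (2R)-5-bromo-7-(methoxymethoxy)-2,3-dihydro-1-benzofuran-2-carboxylate, via ammonium bromide 10 (not isolated), via ammonium ylide 11 (not isolated), via ortho-quinone methide 12 (not isolated), via betaine 13 (not isolated)
Conditions: 8 (1.4 equiv), 9 (1.3 equiv), CH2Cl2, rt; then 6, Cs2CO3 (3 equiv), CH2Cl2, 0 °C to rt
Reagents that add atoms: tert-butyl bromoacetate (9), BrCC(=O)OC(C)(C)C
Why: Proposed new method: Cs2CO3 eliminates 4-methylbenzenesulfinate from 6 to give ortho-quinone methide 12 and deprotonates ammonium bromide 10 to ylide 11, whose carbon adds to the exocyclic CH2 (forming C2–C3 and restoring the arene) to give betaine 13. The phenoxide of 13 then displaces the quinuclidinium group at the same carbon in a 5-exo-tet SN2 closure with inversion, which forms O1–C2 and releases 8. The closest known reaction type is the enantioselective formal [4+1] annulation of cinchona-derived ammonium ylides with ortho-quinone methides generated from 2-(1-tosylalkyl)phenols that bear a substituent on the exocyclic carbon; the terminal CH2 acceptor, where C2 is the only stereocentre formed, is the extension. C2 is controlled by the chiral quinuclidinium alone: either by the ylide face that adds under kinetic control or, if the betaine epimers interconvert by proton exchange at the acidic CH(N+)CO2t-Bu carbon, by the faster-cyclising epimer, the (S)-betaine giving the (R)-ester on inversion. The step needs C-alkylation at the quinone methide CH2 ahead of its oligomerisation, of sulfinate re-addition and of phenol O-alkylation; slow heterogeneous generation from the sulfone with the ylide in excess and no free bromoacetate, the unhindered CH2 terminus whose attack restores aromaticity, and the MOM cap on the neighbouring oxygen should secure this, with the C5 bromide a spectator.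

Step 7
Reactants: 14 tert-butyl (2R)-5-bromo-7-(methoxymethoxy)-2,3-dihydro-1-benzofuran-2-carboxylate
Product: 16 2-[(2R)-5-bromo-7-(methoxymethoxy)-2,3-dihydro-1-benzofuran-2-yl]propan-2-ol, via methyl ketone 15 (not isolated)
Conditions: MeMgBr (4 equiv), THF, −20 °C to rt; aq. NH4Cl
Reagents that add atoms: methylmagnesium bromide, C[Mg]Br
Why: Double Grignard addition to the ester through ketone 15, in which addition should outpace enolisation of the alpha-alkoxy carbonyl compounds so that C2 keeps its configuration.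

Step 8
Reactants: 16 2-[(2R)-5-bromo-7-(methoxymethoxy)-2,3-dihydro-1-benzofuran-2-yl]propan-2-ol
Product: 18 (2R)-2-(2-hydroxypropan-2-yl)-7-(methoxymethoxy)-2,3-dihydro-1-benzofuran-5-carbaldehyde, via aryllithium 17 (not isolated)
Conditions: n-BuLi (2.2 equiv), THF, −78 °C; DMF, −78 to 0 °C; aq. NH4Cl
Reagents that add atoms: N,N-dimethylformamide, CN(C)C=O
Why: The first equivalent of n-BuLi forms the lithium alkoxide and the second effects bromine–lithium exchange at C5, faster at −78 °C than MOM-directed ortho-lithiation, and the aryllithium is formylated by DMF (Bouveault-type formylation).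

Step 9
Reactants: 18 (2R)-2-(2-hydroxypropan-2-yl)-7-(methoxymethoxy)-2,3-dihydro-1-benzofuran-5-carbaldehyde
Product: 19 (2R)-4-bromo-2-(2-hydroxypropan-2-yl)-7-(methoxymethoxy)-2,3-dihydro-1-benzofuran-5-carbaldehyde
Conditions: NBS, DMF, rt, dark
Reagents that add atoms: N-bromosuccinimide, O=C1CCC(=O)N1Br
Why: Electrophilic aromatic bromination should favour C4, which is para to the C7 alkoxy group and ortho to the C3a alkyl group (the orientation seen when 3,4-dialkoxybenzaldehydes brominate para to the 3-alkoxy group), over C6, which is only ortho to OMOM and more crowded.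

Step 10
Reactants: 19 (2R)-4-bromo-2-(2-hydroxypropan-2-yl)-7-(methoxymethoxy)-2,3-dihydro-1-benzofuran-5-carbaldehyde
Product: 20 (2R)-2-(2-hydroxypropan-2-yl)-7-(methoxymethoxy)-4-(3-methylbut-2-en-1-yl)-2,3-dihydro-1-benzofuran-5-carbaldehyde
Conditions: tributyl(3-methylbut-2-en-1-yl)stannane, Pd(PPh3)4 (5 mol %), DMF, 100 °C
Reagents that add atoms: tributyl(3-methylbut-2-en-1-yl)stannane, CCCC[Sn](CCCC)(CCCC)CC=C(C)C
Why: Stille coupling, in which zerovalent palladium inserts into the C4–Br bond activated by the ortho formyl group and the prenyl group is transferred from tin at its CH2 terminus to give the linear prenyl arene.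

Step 11
Reactants: 21 1-(2,4-dihydroxyphenyl)ethan-1-one
Product: 22 1-{2-hydroxy-4-[(3-methylbut-2-en-1-yl)oxy]phenyl}ethan-1-one
Conditions: prenyl bromide (1.1 equiv), K2CO3, acetone, reflux
Reagents that add atoms: 1-bromo-3-methylbut-2-ene (prenyl bromide), CC(C)=CCBr
Why: Williamson etherification at the 4-hydroxyl, the 2-hydroxyl being held in a hydrogen bond to the ketone and far less nucleophilic.

Step 12
Reactants: 20 (2R)-2-(2-hydroxypropan-2-yl)-7-(methoxymethoxy)-4-(3-methylbut-2-en-1-yl)-2,3-dihydro-1-benzofuran-5-carbaldehyde; 22 1-{2-hydroxy-4-[(3-methylbut-2-en-1-yl)oxy]phenyl}ethan-1-one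
Product: 24 (E)-1-{2-hydroxy-4-[(3-methylbut-2-en-1-yl)oxy]phenyl}-3-[(2R)-2-(2-hydroxypropan-2-yl)-7-(methoxymethoxy)-4-(3-methylbut-2-en-1-yl)-2,3-dihydro-1-benzofuran-5-yl]prop-2-en-1-one, via aldol adduct 23 (not isolated)
Conditions: KOH, EtOH–H2O, rt
Reagents that add atoms: none
Why: Claisen–Schmidt condensation, in which the ketone enolate adds to the non-enolisable aldehyde and aldol 23 dehydrates by E1cB to the (E)-enone while the acetal, the prenyl ether and the tertiary alcohol are stable to hydroxide.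

Step 13
Reactants: 24 the (E)-chalcone of step 12
Product: 25 1-{2-hydroxy-4-[(3-methylbut-2-en-1-yl)oxy]phenyl}-3-[(2R)-2-(2-hydroxypropan-2-yl)-7-(methoxymethoxy)-4-(3-methylbut-2-en-1-yl)-2,3-dihydro-1-benzofuran-5-yl]propan-1-one
Conditions: [(Ph3P)CuH]6 (0.6 equiv), H2O (5 equiv), THF, rt
Reagents that add atoms: none
Why: Stryker conjugate reduction, in which the copper hydride delivers hydride only to the beta-carbon of the enone and water protonates the copper enolate, so the trisubstituted alkenes and the allyl aryl ether are left alone (the excess of reagent allows for the phenol).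

Step 14
Reactants: 25 the dihydrochalcone of step 13
Product: 28 2-{3-[(2R)-2-(2-hydroxypropan-2-yl)-7-(methoxymethoxy)-4-(3-methylbut-2-en-1-yl)-2,3-dihydro-1-benzofuran-5-yl]propyl}-5-[(3-methylbut-2-en-1-yl)oxy]phenol, via aryl ethyl carbonate 26 (not isolated), via ortho-quinone methide 27 (not isolated)
Conditions: ClCO2Et, Et3N, THF, 0 °C; then NaBH4, H2O–THF, 0 °C to rt
Reagents that add atoms: none
Why: Ortho-hydroxyl-assisted deoxygenation of an aryl ketone, in which borohydride reduces the ketone of carbonate 26, the alkoxide takes over the carbonate, the phenoxide expels ethyl carbonate to give quinone methide 27 and a second hydride adds to its exocyclic carbon; the tertiary alcohol is not acylated at 0 °C.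

Step 15
Reactants: 28 the diarylpropane prenyl ether of step 14
Product: 30 4-{3-[(2R)-2-(2-hydroxypropan-2-yl)-7-(methoxymethoxy)-4-(3-methylbut-2-en-1-yl)-2,3-dihydro-1-benzofuran-5-yl]propyl}-6-(2-methylbut-3-en-2-yl)benzene-1,3-diol, via dienone 29 (not isolated)
Conditions: EtOH–H2O (4:1), 130 °C, sealed tube
Reagents that add atoms: none
Why: Aromatic Claisen rearrangement, in which the [3,3] shift joins the tertiary carbon of the prenyl group to the ring and should choose the ortho carbon para to the free hydroxyl over the crowded carbon between the two oxygens (no chelated carbonyl remains to bias it otherwise), dienone 29 then tautomerising to the resorcinol.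

Step 16
Reactants: 30 the MOM ether of step 15
Product: 31 4-{3-[(2R)-7-hydroxy-2-(2-hydroxypropan-2-yl)-4-(3-methylbut-2-en-1-yl)-2,3-dihydro-1-benzofuran-5-yl]propyl}-6-(2-methylbut-3-en-2-yl)benzene-1,3-diol
Conditions: HCl (1 M), MeOH, rt
Reagents that add atoms: none
Why: Acid-catalysed acetal exchange with methanol removes the MOM group, and dilute acid at room temperature should leave both alkenes and the tertiary alcohol intact.

**Compound list**

1 | 2,3-dihydroxybenzaldehyde | O=Cc1cccc(O)c1O | starting material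
2 | 2-hydroxy-3-(methoxymethoxy)benzaldehyde | O=Cc1cccc(OCOC)c1O | intermediate
3 | 5-bromo-2-hydroxy-3-(methoxymethoxy)benzaldehyde | O=Cc1cc(Br)cc(OCOC)c1O | intermediate
4 | 4-bromo-2-(hydroxymethyl)-6-(methoxymethoxy)phenol | OCc1cc(Br)cc(OCOC)c1O | intermediate
5 | sodium 4-methylbenzenesulfinate | Cc1ccc(cc1)S(=O)[O-].[Na+] | starting material
6 | 4-bromo-2-(methoxymethoxy)-6-[(4-methylbenzenesulfonyl)methyl]phenol | Cc1ccc(cc1)S(=O)(=O)Cc1cc(Br)cc(OCOC)c1O | intermediate
7 | quinine or quinidine (configuration of the alkaloid not encoded in the SMILES of 7, 8, 10, 11 and 13) | COC1=CC2=C(C=CN=C2C=C1)C(C3CC4CCN3CC4C=C)O | starting material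
8 | O-methylquinine or O-methylquinidine (C9 methyl ether) | COC1=CC2=C(C=CN=C2C=C1)C(C3CC4CCN3CC4C=C)OC | intermediate
9 | tert-butyl bromoacetate | BrCC(=O)OC(C)(C)C | starting material
10 | N-(2-tert-butoxy-2-oxoethyl)-O-methylquininium or -quinidinium bromide (alkylated at the quinuclidine nitrogen) | COC1=CC2=C(C=CN=C2C=C1)C(C3CC4CC[N+]3(CC(=O)OC(C)(C)C)CC4C=C)OC.[Br-] | intermediate (not isolated)
11 | ammonium ylide of 10 (carbanion between N+ and the ester) | COC1=CC2=C(C=CN=C2C=C1)C(C3CC4CC[N+]3([CH-]C(=O)OC(C)(C)C)CC4C=C)OC | intermediate (not isolated)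
12 | 4-bromo-2-(methoxymethoxy)-6-methylidenecyclohexa-2,4-dien-1-one | C=C1C=C(Br)C=C(OCOC)C1=O | intermediate (not isolated)
13 | betaine: O-methylquininium or O-methylquinidinium bearing on nitrogen the (1S)-1-(tert-butoxycarbonyl)-2-[5-bromo-3-(methoxymethoxy)-2-oxidophenyl]ethyl group | COC1=CC2=C(C=CN=C2C=C1)C(C3CC4CC[N+]3([C@@H](Cc5cc(Br)cc(OCOC)c5[O-])C(=O)OC(C)(C)C)CC4C=C)OC | intermediate (not isolated)
14 | tert-butyl (2R)-5-bromo-7-(methoxymethoxy)-2,3-dihydro-1-benzofuran-2-carboxylate | Brc1cc(OCOC)c2c(c1)C[C@H](C(=O)OC(C)(C)C)O2 | intermediate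
15 | 1-[(2R)-5-bromo-7-(methoxymethoxy)-2,3-dihydro-1-benzofuran-2-yl]ethan-1-one | Brc1cc(OCOC)c2c(c1)C[C@H](C(C)=O)O2 | intermediate (not isolated)
16 | 2-[(2R)-5-bromo-7-(methoxymethoxy)-2,3-dihydro-1-benzofuran-2-yl]propan-2-ol | Brc1cc(OCOC)c2c(c1)C[C@H](C(C)(C)O)O2 | intermediate
17 | lithium 2-[(2R)-5-lithio-7-(methoxymethoxy)-2,3-dihydro-1-benzofuran-2-yl]propan-2-olate | [Li]c1cc(OCOC)c2c(c1)C[C@H](C(C)(C)O[Li])O2 | intermediate (not isolated)
18 | (2R)-2-(2-hydroxypropan-2-yl)-7-(methoxymethoxy)-2,3-dihydro-1-benzofuran-5-carbaldehyde | O=Cc1cc(OCOC)c2c(c1)C[C@H](C(C)(C)O)O2 | intermediate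
19 | (2R)-4-bromo-2-(2-hydroxypropan-2-yl)-7-(methoxymethoxy)-2,3-dihydro-1-benzofuran-5-carbaldehyde | O=Cc1cc(OCOC)c2c(c1Br)C[C@H](C(C)(C)O)O2 | intermediate
20 | (2R)-2-(2-hydroxypropan-2-yl)-7-(methoxymethoxy)-4-(3-methylbut-2-en-1-yl)-2,3-dihydro-1-benzofuran-5-carbaldehyde | O=Cc1cc(OCOC)c2c(c1CC=C(C)C)C[C@H](C(C)(C)O)O2 | intermediate
21 | 1-(2,4-dihydroxyphenyl)ethan-1-one | CC(=O)c1ccc(O)cc1O | starting material
22 | 1-{2-hydroxy-4-[(3-methylbut-2-en-1-yl)oxy]phenyl}ethan-1-one | CC(=O)c1ccc(OCC=C(C)C)cc1O | intermediate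
23 | aldol adduct: 3-hydroxy-1-{2-hydroxy-4-[(3-methylbut-2-en-1-yl)oxy]phenyl}-3-[ring B aryl of 20]propan-1-one, mixture of carbinol epimers | O=C(CC(O)c1cc(OCOC)c2c(c1CC=C(C)C)C[C@H](C(C)(C)O)O2)c1ccc(OCC=C(C)C)cc1O | intermediate (not isolated)
24 | (E)-1-{2-hydroxy-4-[(3-methylbut-2-en-1-yl)oxy]phenyl}-3-[(2R)-2-(2-hydroxypropan-2-yl)-7-(methoxymethoxy)-4-(3-methylbut-2-en-1-yl)-2,3-dihydro-1-benzofuran-5-yl]prop-2-en-1-one | O=C(/C=C/c1cc(OCOC)c2c(c1CC=C(C)C)C[C@H](C(C)(C)O)O2)c1ccc(OCC=C(C)C)cc1O | intermediate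
25 | 1-{2-hydroxy-4-[(3-methylbut-2-en-1-yl)oxy]phenyl}-3-[(2R)-2-(2-hydroxypropan-2-yl)-7-(methoxymethoxy)-4-(3-methylbut-2-en-1-yl)-2,3-dihydro-1-benzofuran-5-yl]propan-1-one | O=C(CCc1cc(OCOC)c2c(c1CC=C(C)C)C[C@H](C(C)(C)O)O2)c1ccc(OCC=C(C)C)cc1O | intermediate
26 | ethyl carbonate of the phenol of 25 | O=C(CCc1cc(OCOC)c2c(c1CC=C(C)C)C[C@H](C(C)(C)O)O2)c1ccc(OCC=C(C)C)cc1OC(=O)OCC | intermediate (not isolated)
27 | ring A ortho-quinone methide: 6-{3-[ring B aryl]propylidene}-3-[(3-methylbut-2-en-1-yl)oxy]cyclohexa-2,4-dien-1-one | CC(C)=CCOC1=CC(=O)C(=CCCc2cc(OCOC)c3c(c2CC=C(C)C)C[C@H](C(C)(C)O)O3)C=C1 | intermediate (not isolated)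
28 | 2-{3-[(2R)-2-(2-hydroxypropan-2-yl)-7-(methoxymethoxy)-4-(3-methylbut-2-en-1-yl)-2,3-dihydro-1-benzofuran-5-yl]propyl}-5-[(3-methylbut-2-en-1-yl)oxy]phenol | CC(C)=CCOc1ccc(CCCc2cc(OCOC)c3c(c2CC=C(C)C)C[C@H](C(C)(C)O)O3)c(O)c1 | intermediate
29 | Claisen dienone: 3-hydroxy-6-(2-methylbut-3-en-2-yl)-4-{3-[ring B aryl]propyl}cyclohexa-2,4-dien-1-one, mixture of epimers at the sp3 ring carbon | C=CC(C)(C)C1C=C(CCCc2cc(OCOC)c3c(c2CC=C(C)C)C[C@H](C(C)(C)O)O3)C(O)=CC1=O | intermediate (not isolated)
30 | 4-{3-[(2R)-2-(2-hydroxypropan-2-yl)-7-(methoxymethoxy)-4-(3-methylbut-2-en-1-yl)-2,3-dihydro-1-benzofuran-5-yl]propyl}-6-(2-methylbut-3-en-2-yl)benzene-1,3-diol | C=CC(C)(C)c1cc(CCCc2cc(OCOC)c3c(c2CC=C(C)C)C[C@H](C(C)(C)O)O3)c(O)cc1O | intermediate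
31 | 4-{3-[(2R)-7-hydroxy-2-(2-hydroxypropan-2-yl)-4-(3-methylbut-2-en-1-yl)-2,3-dihydro-1-benzofuran-5-yl]propyl}-6-(2-methylbut-3-en-2-yl)benzene-1,3-diol (CNP0189999.1) | C=CC(C)(C)c1cc(CCCc2cc(O)c3c(c2CC=C(C)C)C[C@H](C(C)(C)O)O3)c(O)cc1O | target

**Count and risks**

Total steps: 16. Longest linear sequence: 14 steps (steps 1–4, 6–10 and 12–16, from 1); steps 5 and 11 are side branches.

Step 6 (the proposed extension). What may go wrong: weak discrimination by the chiral quinuclidinium when only the ylide carbon becomes stereogenic (low enantiomeric purity at C2), or oligomerisation of the unsubstituted quinone methide before the ylide captures it. Fallback with known reactions only, setting out from 6 and rejoining at 16: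
- 6 is treated with 2-methylprop-1-enylmagnesium bromide (2.5 equiv, THF, −78 to 0 °C). The first equivalent triggers sulfinate loss and the second adds 1,4 to the quinone methide, giving 4-bromo-2-(methoxymethoxy)-6-(3-methylbut-2-en-1-yl)phenol F1.
- Silylation (TBSCl, imidazole, DMF) gives tert-butyl[4-bromo-2-(methoxymethoxy)-6-(3-methylbut-2-en-1-yl)phenoxy]dimethylsilane F2.
- Shi epoxidation with the ketone catalyst of the L-fructose series (Oxone, K2CO3, MeCN–dimethoxymethane–H2O, 0 °C) should give, by the spiro transition-state model, tert-butyl(4-bromo-2-{[(2S)-3,3-dimethyloxiran-2-yl]methyl}-6-(methoxymethoxy)phenoxy)dimethylsilane F3.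
- TBAF in THF frees the phenoxide, which opens the epoxide at its secondary carbon in a 5-exo closure with inversion and gives carbinol 16 directly.

Step 15. What may go wrong: migration of the allyl unit to the ring carbon between the two oxygens, and onward reaction of the new ortho-(1,1-dimethylallyl)phenol under heat (cyclisation onto the alkene, abnormal Claisen isomerisation). Fallback by steric steering, setting out from 28 and rejoining at 30:
- The free phenol of 28 is silylated (TIPSCl, imidazole, DMF) to tri(propan-2-yl)silyl ether F4, which walls off the carbon between the oxygens and removes the acidic phenol.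
- Rearrangement (N,N-diethylaniline, 180 °C) should then give 2-(2-methylbut-3-en-2-yl)-4-{3-[(2R)-2-(2-hydroxypropan-2-yl)-7-(methoxymethoxy)-4-(3-methylbut-2-en-1-yl)-2,3-dihydro-1-benzofuran-5-yl]propyl}-5-{[tri(propan-2-yl)silyl]oxy}phenol F5.
- TBAF in THF returns 30.

Step 9. What may go wrong: bromination at C6 (ortho to OMOM) instead of, or in addition to, C4. Fallback that changes the directing group, setting out from 18 and rejoining at 19:
- The MOM group of 18 is removed (HCl, MeOH, rt) to give (2R)-7-hydroxy-2-(2-hydroxypropan-2-yl)-2,3-dihydro-1-benzofuran-5-carbaldehyde F6.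
- The free phenol directs a para-selective bromination with Bu4NBr3 (CH2Cl2–MeOH, rt) to C4, giving (2R)-4-bromo-7-hydroxy-2-(2-hydroxypropan-2-yl)-2,3-dihydro-1-benzofuran-5-carbaldehyde F7.
- Re-protection of the phenol (MOMCl, K2CO3, acetone) gives 19.

**Further compounds**

F1 | step 6 | 4-bromo-2-(methoxymethoxy)-6-(3-methylbut-2-en-1-yl)phenol | CC(C)=CCc1cc(Br)cc(OCOC)c1O
F2 | step 6 | tert-butyl[4-bromo-2-(methoxymethoxy)-6-(3-methylbut-2-en-1-yl)phenoxy]dimethylsilane | CC(C)=CCc1cc(Br)cc(OCOC)c1O[Si](C)(C)C(C)(C)C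
F3 | step 6 | tert-butyl(4-bromo-2-{[(2S)-3,3-dimethyloxiran-2-yl]methyl}-6-(methoxymethoxy)phenoxy)dimethylsilane | CC1(C)O[C@H]1Cc2cc(Br)cc(OCOC)c2O[Si](C)(C)C(C)(C)C
F4 | step 15 | tri(propan-2-yl)silyl ether of 28 at the phenol oxygen ortho to the propyl chain | CC(C)=CCOc1ccc(CCCc2cc(OCOC)c3c(c2CC=C(C)C)C[C@H](C(C)(C)O)O3)c(O[Si](C(C)C)(C(C)C)C(C)C)c1
F5 | step 15 | 2-(2-methylbut-3-en-2-yl)-4-{3-[(2R)-2-(2-hydroxypropan-2-yl)-7-(methoxymethoxy)-4-(3-methylbut-2-en-1-yl)-2,3-dihydro-1-benzofuran-5-yl]propyl}-5-{[tri(propan-2-yl)silyl]oxy}phenol | C=CC(C)(C)c1cc(CCCc2cc(OCOC)c3c(c2CC=C(C)C)C[C@H](C(C)(C)O)O3)c(O[Si](C(C)C)(C(C)C)C(C)C)cc1O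
F6 | step 9 | (2R)-7-hydroxy-2-(2-hydroxypropan-2-yl)-2,3-dihydro-1-benzofuran-5-carbaldehyde | O=Cc1cc(O)c2c(c1)C[C@H](C(C)(C)O)O2
F7 | step 9 | (2R)-4-bromo-7-hydroxy-2-(2-hydroxypropan-2-yl)-2,3-dihydro-1-benzofuran-5-carbaldehyde | O=Cc1cc(O)c2c(c1Br)C[C@H](C(C)(C)O)O2
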